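**Retrosynthetic overview**

- Last C–C bond, C6′–C7′: electrochemical nickel-catalysed decarboxylative alkenylation of a ring-bearing acid with an (E)-alkenyl iodide. The same cell strips the two sulfonyl groups from the linchpin carbon C1′. α-Methylenation and deprotection follow.
- The oxane ring is the only ring; it is bought, not built, and is present from step 1. 3,4-Di-O-acetyl-D-xylal plus a ketene silyl acetal (Ferrier) sets C2; Pd allylic alkylation with bis(phenylsulfonyl)methane sets C5 with retention; then H2.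
- C1′–C2′: a second Pd allylic alkylation of that disulfone carbon with the C7 allylic acetate acid cut out of geranyl acetate (ozonolysis, Pinnick).
- Alkenyl iodide (C7′–C13′, carries C11′): methyl (R)-glycidate, MeMgCl then propargyl Grignard, silylation, dehydration, Zr-catalysed carboalumination and iodination.

Assumption: the target is the (2R,5S,11′R) acid as drawn; ring atoms are O1, C2–C6 and the side chain is C1′–C13′ counted from the ring; 3,4-di-O-acetyl-D-xylal (from D-xylose) and methyl (R)-glycidate (from L-serine) are bought.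

**Route**

Step 1
Reactants: 1 3,4-di-O-acetyl-D-xylal; 2 1-(tert-butyldimethylsilyloxy)-1-methoxyethene
Product: 3 methyl 2-[(2S,5S)-5-acetoxy-5,6-dihydro-2H-pyran-2-yl]acetate
Conditions: TMSOTf (10 mol %), MeCN, −40 → −20 °C
Reagents that add atoms: none
Why: Ferrier C-glycosylation (allylic oxocarbenium from loss of the allylic acetate, Mukaiyama-type attack at the anomeric carbon) in which the nucleophile enters anti to the remaining acetoxy group, so the new C2 centre (2,5-trans) is controlled by the D-xylose-derived acetoxy carbon, whose label changes from R to S only through CIP ranking.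

Step 2
Reactants: 3 methyl 2-[(2S,5S)-5-acetoxy-5,6-dihydro-2H-pyran-2-yl]acetate; 4 bis(phenylsulfonyl)methane
Product: 5 methyl 2-[(2S,5S)-5-[bis(phenylsulfonyl)methyl]-5,6-dihydro-2H-pyran-2-yl]acetate
Conditions: 4 (2.0 equiv), NaH (1.9 equiv), Pd(PPh3)4 (5 mol %), THF, 65 °C
Reagents that add atoms: none
Why: Tsuji–Trost allylic alkylation in which zerovalent palladium ionises the acetate with inversion and the soft disulfonyl carbanion attacks the less hindered allyl terminus anti to palladium, so C–C replaces C–O at C5 with net retention and the 2,5-trans relation is kept.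

Step 3
Reactants: 5 methyl 2-[(2S,5S)-5-[bis(phenylsulfonyl)methyl]-5,6-dihydro-2H-pyran-2-yl]acetate
Product: 6 methyl 2-[(2R,5S)-5-[bis(phenylsulfonyl)methyl]oxan-2-yl]acetate
Conditions: H2 (1 atm), 5% Pd/C, EtOAc, 20 °C
Reagents that add atoms: none
Why: Heterogeneous hydrogenation of the ring cis-alkene, which touches no stereocentre (C2 is now labelled R only because the CIP ranking changes).

Step 4
Reactants: 7 geranyl acetate
Product: 9 (E)-6-acetoxy-4-methylhex-4-enoic acid, via aldehyde 8 (not isolated)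
Conditions: O3, CH2Cl2–pyridine, −78 °C (Sudan Red 7B end point); Me2S, → 20 °C; evaporate; NaClO2, NaH2PO4, 2-methyl-2-butene, t-BuOH–H2O, 0 → 20 °C
Reagents that add atoms: ozone [O-][O+]=O; sodium chlorite [Na+].[O-]Cl=O
Why: Chemoselective ozonolysis of the electron-rich terminal alkene (the other alkene is deactivated by the allylic acetate) followed by Pinnick oxidation of the crude aldehyde, leaving the E-alkene untouched.

Step 5
Reactants: 6 methyl 2-[(2R,5S)-5-[bis(phenylsulfonyl)methyl]oxan-2-yl]acetate; 9 (E)-6-acetoxy-4-methylhex-4-enoic acid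
Product: 10 (E)-7-[(3S,6R)-6-(2-methoxy-2-oxoethyl)oxan-3-yl]-4-methyl-7,7-bis(phenylsulfonyl)hept-4-enoic acid
Conditions: NaH (2.1 equiv), Pd(PPh3)4 (5 mol %), THF–DMSO, 60 °C; then 1 M HCl
Reagents that add atoms: none
Why: Second Tsuji–Trost allylic alkylation in which the bulky tertiary disulfonyl carbanion attacks the primary terminus of the prenyl-type allylpalladium to give the linear E product (C1′–C2′ bond), with no stereocentre formed or touched.

Step 6
Reactants: 11 methyl (R)-glycidate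
Product: 13 (3R)-2-methylhept-6-yne-2,3-diol, via magnesium alkoxide 12 (not isolated)
Conditions: MeMgCl (2.05 equiv), THF, −78 → −40 °C; then HC≡CCH2MgBr (1.5 equiv), Et2O, −40 → 0 °C; aq. NH4Cl
Reagents that add atoms: methylmagnesium chloride C[Mg]Cl; propargylmagnesium bromide C#CC[Mg]Br
Why: Double Grignard addition to the ester and then SN2 opening of the epoxide at its CH2 terminus by the propargyl (allenyl) Grignard reagent, so the C–O bond at the serine-derived stereocentre (the future C11′) is never broken.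

Step 7
Reactants: 13 (3R)-2-methylhept-6-yne-2,3-diol
Product: 14 (3R)-3-(tert-butyldimethylsilyloxy)-2-methylhept-6-yn-2-ol
Conditions: TBSCl (1.1 equiv), imidazole, DMF, 0 → 20 °C
Reagents that add atoms: tert-butyldimethylsilyl chloride CC(C)(C)[Si](C)(C)Cl
Why: Selective silyl ether formation at the secondary hydroxyl, the tertiary one being too hindered for TBSCl–imidazole.

Step 8
Reactants: 14 (3R)-3-(tert-butyldimethylsilyloxy)-2-methylhept-6-yn-2-ol
Product: 15 tert-butyldimethyl{[(3R)-2-methylhept-1-en-6-yn-3-yl]oxy}silane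
Conditions: SOCl2, pyridine, CH2Cl2, −20 → 0 °C
Reagents that add atoms: none
Why: Chlorosulfite E2 dehydration of the tertiary alcohol toward an unhindered methyl hydrogen gives the isopropenyl group without touching the stereocentre.

Step 9
Reactants: 15 tert-butyldimethyl{[(3R)-2-methylhept-1-en-6-yn-3-yl]oxy}silane
Product: 17 tert-butyl{[(3R,6E)-7-iodo-2,6-dimethylhepta-1,6-dien-3-yl]oxy}dimethylsilane, via alkenylalane 16 (not isolated)
Conditions: Me3Al (3 equiv), Cp2ZrCl2 (0.25 equiv), H2O (1 equiv), CH2Cl2, −20 → 20 °C; then I2, THF, −30 → 0 °C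
Reagents that add atoms: trimethylaluminium C[Al](C)C; iodine II
Why: Negishi zirconium-catalysed syn-carboalumination of the terminal alkyne (methyl to the internal carbon) and iodinolysis with retention give the E-trisubstituted alkenyl iodide.

Step 10
Reactants: 10 (E)-7-[(3S,6R)-6-(2-methoxy-2-oxoethyl)oxan-3-yl]-4-methyl-7,7-bis(phenylsulfonyl)hept-4-enoic acid; 17 tert-butyl{[(3R,6E)-7-iodo-2,6-dimethylhepta-1,6-dien-3-yl]oxy}dimethylsilane
Product: 20 methyl 2-[(2R,5S)-5-[(3E,7E,11R)-11-(tert-butyldimethylsilyloxy)-4,8,12-trimethyltrideca-3,7,12-trien-1-yl]oxan-2-yl]acetate, via phthalimide ester 18 (not isolated), via coupled disulfone 19 (not isolated)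
Conditions: 10 (1.3 equiv), N-hydroxyphthalimide, DIC, DMAP (5 mol %), CH2Cl2, 20 °C, evaporate; then 17 (1.0 equiv), NiCl2·6H2O (20 mol %), 2,2′-bipyridine (20 mol %), AgNO3 (0.3 equiv), LiCl, DMF, Mg anode, RVC cathode, undivided cell, constant current, 2.5 F/mol, 20 °C; then MeOH (20 equiv), current continued (about 8 F/mol)
Reagents that add atoms: none
Why: Proposed new method: a one-cell sequence in which the N-acyloxyphthalimide is reduced by low-valent nickel–bipyridine at the silver-coated cathode (about −1.2 V vs SCE) to the primary C6′ radical, which is captured by the alkenylnickel species from 17 and reductively eliminated with retention of the E geometry to form the C6′–C7′ bond, after which methanol is added and the potential is allowed to fall so that the quaternary geminal disulfone (about −1.8 V) and then the monosulfone (about −2.3 V) undergo two-electron C–S cleavage to sulfinate and a carbanion that methanol protonates, leaving C1′ as CH2 with no stereocentre touched; the closest known reaction types are the nickel-electrocatalysed decarboxylative alkenylation of redox-active esters with alkenyl iodides and the Mg/MeOH or cathodic desulfonylation of geminal disulfones, neither of which has been run on a disulfone-bearing redox-active ester or combined in one cell.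

Step 11
Reactants: 20 methyl 2-[(2R,5S)-5-[(3E,7E,11R)-11-(tert-butyldimethylsilyloxy)-4,8,12-trimethyltrideca-3,7,12-trien-1-yl]oxan-2-yl]acetate
Product: 23 methyl 2-[(2R,5S)-5-[(3E,7E,11R)-11-(tert-butyldimethylsilyloxy)-4,8,12-trimethyltrideca-3,7,12-trien-1-yl]oxan-2-yl]prop-2-enoate, via Mannich base 21 (not isolated), via ammonium iodide 22 (not isolated)
Conditions: LiN(i-Pr)2, THF, −78 °C; CH2=NMe2 I, −78 → 0 °C; then MeI, 20 °C; then DBU, 20 °C
Reagents that add atoms: N,N-dimethylmethyleneiminium iodide (Eschenmoser's salt) C=[N+](C)C.[I-]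
Why: Ester-enolate Mannich reaction with Eschenmoser's salt, N-methylation and E1cB loss of trimethylamine (α-methylenation) build the acrylate without epimerising C2.

Step 12
Reactants: 23 methyl 2-[(2R,5S)-5-[(3E,7E,11R)-11-(tert-butyldimethylsilyloxy)-4,8,12-trimethyltrideca-3,7,12-trien-1-yl]oxan-2-yl]prop-2-enoate
Product: 25 2-[(2R,5S)-5-[(3E,7E,11R)-11-hydroxy-4,8,12-trimethyltrideca-3,7,12-trien-1-yl]oxan-2-yl]prop-2-enoic acid, via hydroxy ester 24 (not isolated)
Conditions: Bu4NF, THF, 0 → 20 °C; then LiOH·H2O, THF–MeOH–H2O, 20 °C; then 1 M HCl to pH 3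
Reagents that add atoms: lithium hydroxide [Li+].[OH-]
Why: Fluoride desilylation followed by saponification of the acrylate ester frees the allylic alcohol and the acid without affecting any stereocentre.

**Compound list**

1 | 3,4-di-O-acetyl-D-xylal, (3R,4R)-3,4-dihydro-2H-pyran-3,4-diyl diacetate | CC(=O)O[C@@H]1COC=C[C@H]1OC(C)=O | starting material
2 | 1-(tert-butyldimethylsilyloxy)-1-methoxyethene | C=C(OC)O[Si](C)(C)C(C)(C)C | starting material
3 | methyl 2-[(2S,5S)-5-acetoxy-5,6-dihydro-2H-pyran-2-yl]acetate (2,5-trans) | COC(=O)C[C@H]1C=C[C@H](OC(C)=O)CO1 | intermediate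
4 | bis(phenylsulfonyl)methane | O=S(=O)(CS(=O)(=O)c1ccccc1)c1ccccc1 | starting material
5 | methyl 2-[(2S,5S)-5-[bis(phenylsulfonyl)methyl]-5,6-dihydro-2H-pyran-2-yl]acetate | COC(=O)C[C@H]1C=C[C@H](C(S(=O)(=O)c2ccccc2)S(=O)(=O)c2ccccc2)CO1 | intermediate
6 | methyl 2-[(2R,5S)-5-[bis(phenylsulfonyl)methyl]oxan-2-yl]acetate | COC(=O)C[C@H]1CC[C@H](C(S(=O)(=O)c2ccccc2)S(=O)(=O)c2ccccc2)CO1 | intermediate
7 | geranyl acetate, (2E)-3,7-dimethylocta-2,6-dien-1-yl acetate | CC(=O)OC/C=C(\C)CCC=C(C)C | starting material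
8 | (E)-6-acetoxy-4-methylhex-4-enal | CC(=O)OC/C=C(\C)CCC=O | intermediate
9 | (E)-6-acetoxy-4-methylhex-4-enoic acid | CC(=O)OC/C=C(\C)CCC(=O)O | intermediate
10 | (E)-7-[(3S,6R)-6-(2-methoxy-2-oxoethyl)oxan-3-yl]-4-methyl-7,7-bis(phenylsulfonyl)hept-4-enoic acid | OC(=O)CC/C(C)=C/CC(S(=O)(=O)c1ccccc1)(S(=O)(=O)c1ccccc1)[C@H]1CC[C@H](CC(=O)OC)OC1 | intermediate
11 | methyl (R)-glycidate, methyl (2R)-oxirane-2-carboxylate | COC(=O)[C@H]1CO1 | starting material
12 | chloromagnesium 2-[(2R)-oxiran-2-yl]propan-2-olate | CC(C)(O[Mg]Cl)[C@H]1CO1 | intermediate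
13 | (3R)-2-methylhept-6-yne-2,3-diol | CC(C)(O)[C@H](O)CCC#C | intermediate
14 | (3R)-3-(tert-butyldimethylsilyloxy)-2-methylhept-6-yn-2-ol | CC(C)(O)[C@H](O[Si](C)(C)C(C)(C)C)CCC#C | intermediate
15 | tert-butyldimethyl{[(3R)-2-methylhept-1-en-6-yn-3-yl]oxy}silane | C=C(C)[C@H](O[Si](C)(C)C(C)(C)C)CCC#C | intermediate
16 | [(1E,5R)-5-(tert-butyldimethylsilyloxy)-2,6-dimethylhepta-1,6-dien-1-yl]dimethylalane | C=C(C)[C@H](O[Si](C)(C)C(C)(C)C)CC/C(C)=C/[Al](C)C | intermediate
17 | tert-butyl{[(3R,6E)-7-iodo-2,6-dimethylhepta-1,6-dien-3-yl]oxy}dimethylsilane | C=C(C)[C@H](O[Si](C)(C)C(C)(C)C)CC/C(C)=C/I | intermediate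
18 | 1,3-dioxoisoindolin-2-yl (E)-7-[(3S,6R)-6-(2-methoxy-2-oxoethyl)oxan-3-yl]-4-methyl-7,7-bis(phenylsulfonyl)hept-4-enoate | O=C(CC/C(C)=C/CC(S(=O)(=O)c1ccccc1)(S(=O)(=O)c1ccccc1)[C@H]1CC[C@H](CC(=O)OC)OC1)ON1C(=O)c2ccccc2C1=O | intermediate
19 | methyl 2-[(2R,5S)-5-[(3E,7E,11R)-11-(tert-butyldimethylsilyloxy)-4,8,12-trimethyl-1,1-bis(phenylsulfonyl)trideca-3,7,12-trien-1-yl]oxan-2-yl]acetate | C=C(C)[C@H](O[Si](C)(C)C(C)(C)C)CC/C(C)=C/CC/C(C)=C/CC(S(=O)(=O)c1ccccc1)(S(=O)(=O)c1ccccc1)[C@H]1CC[C@H](CC(=O)OC)OC1 | intermediate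
20 | methyl 2-[(2R,5S)-5-[(3E,7E,11R)-11-(tert-butyldimethylsilyloxy)-4,8,12-trimethyltrideca-3,7,12-trien-1-yl]oxan-2-yl]acetate | C=C(C)[C@H](O[Si](C)(C)C(C)(C)C)CC/C(C)=C/CC/C(C)=C/CC[C@H]1CC[C@H](CC(=O)OC)OC1 | intermediate
21 | methyl 3-(dimethylamino)-2-[(2R,5S)-5-[(3E,7E,11R)-11-(tert-butyldimethylsilyloxy)-4,8,12-trimethyltrideca-3,7,12-trien-1-yl]oxan-2-yl]propanoate (both epimers at the propanoate C2) | C=C(C)[C@H](O[Si](C)(C)C(C)(C)C)CC/C(C)=C/CC/C(C)=C/CC[C@H]1CC[C@H](C(CN(C)C)C(=O)OC)OC1 | intermediate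
22 | trimethylammonium iodide of 21, 3-methoxy-3-oxo-2-[(2R,5S)-5-(side chain)oxan-2-yl]-N,N,N-trimethylpropan-1-aminium iodide | C=C(C)[C@H](O[Si](C)(C)C(C)(C)C)CC/C(C)=C/CC/C(C)=C/CC[C@H]1CC[C@H](C(C[N+](C)(C)C)C(=O)OC)OC1.[I-] | intermediate
23 | methyl 2-[(2R,5S)-5-[(3E,7E,11R)-11-(tert-butyldimethylsilyloxy)-4,8,12-trimethyltrideca-3,7,12-trien-1-yl]oxan-2-yl]prop-2-enoate | C=C(C)[C@H](O[Si](C)(C)C(C)(C)C)CC/C(C)=C/CC/C(C)=C/CC[C@H]1CC[C@H](C(=C)C(=O)OC)OC1 | intermediate
24 | methyl 2-[(2R,5S)-5-[(3E,7E,11R)-11-hydroxy-4,8,12-trimethyltrideca-3,7,12-trien-1-yl]oxan-2-yl]prop-2-enoate | C=C(C)[C@H](O)CC/C(C)=C/CC/C(C)=C/CC[C@H]1CC[C@H](C(=C)C(=O)OC)OC1 | intermediate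
25 | 2-[(2R,5S)-5-[(3E,7E,11R)-11-hydroxy-4,8,12-trimethyltrideca-3,7,12-trien-1-yl]oxan-2-yl]prop-2-enoic acid | C=C(C)[C@H](O)CC/C(C)=C/CC/C(C)=C/CC[C@H]1CC[C@H](C(=C)C(=O)O)OC1 | target

**Count and risks**

Total: 12 steps (telescoped operations counted once). Longest linear sequence: 7 steps (1 → 3 → 5 → 6 → 10 → 20 → 23 → 25, or equally 11 → 13 → 14 → 15 → 17 → 20 → 23 → 25).

Most likely to fail, first: step 10, the proposed new one-cell coupling and desulfonylation. The disulfone may be cleaved too early or the second sulfonyl group may resist. The fallback uses only known chemistry and sets out from 10. Mg turnings in MeOH at 50 °C remove both sulfonyl groups to give (E)-7-[(3S,6R)-6-(2-methoxy-2-oxoethyl)oxan-3-yl]-4-methylhept-4-enoic acid F1. N-Hydroxyphthalimide and DIC convert it into 1,3-dioxoisoindolin-2-yl (E)-7-[(3S,6R)-6-(2-methoxy-2-oxoethyl)oxan-3-yl]-4-methylhept-4-enoate F2. F2 is coupled with 17 by the established NiCl2·6H2O, 2,2′-bipyridine, AgNO3, Mg-anode, RVC-cathode electrolysis with no methanol stage. The fallback comes back to the route at 20.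

Second: step 5, where a quaternary disulfone carbon is made next to the ring and the hindered anion of 6 may react slowly. The fallback reverses the order of the two allylations and sets out from 3, with 4 and 9. The unhindered anion of 4 is first allylated with 9 (Pd(PPh3)4, NaH, THF) to give (E)-4-methyl-7,7-bis(phenylsulfonyl)hept-4-enoic acid F3. The dianion of F3 is then the nucleophile toward 3 (Pd(PPh3)4, net retention) and gives (E)-7-[(3S,6S)-6-(2-methoxy-2-oxoethyl)-3,6-dihydro-2H-pyran-3-yl]-4-methyl-7,7-bis(phenylsulfonyl)hept-4-enoic acid F4. Homogeneous hydrogenation with RhCl(PPh3)3 and H2 then reduces only the ring cis-alkene and not the trisubstituted one. The fallback comes back at 10.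

Third: step 1, where the facial selectivity of the Ferrier addition (anti to the acetate) may be modest. The fallback replaces the intermolecular addition by a suprafacial sigmatropic transfer and sets out from 1. Ireland–Claisen rearrangement (LiN(SiMe3)2, Me3SiCl, THF, −78 → 20 °C, kept at or below 20 °C so that only the glycal ester rearranges; aqueous work-up) carries the allylic acetate across its own face to the anomeric carbon and gives 2-[(2S,5S)-5-acetoxy-5,6-dihydro-2H-pyran-2-yl]acetic acid F5. Me3SiCHN2 in MeOH esterifies F5 and the route is rejoined at 3.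

**Further compounds**

F1 | step 10 | (E)-7-[(3S,6R)-6-(2-methoxy-2-oxoethyl)oxan-3-yl]-4-methylhept-4-enoic acid | OC(=O)CC/C(C)=C/CC[C@H]1CC[C@H](CC(=O)OC)OC1
F2 | step 10 | 1,3-dioxoisoindolin-2-yl (E)-7-[(3S,6R)-6-(2-methoxy-2-oxoethyl)oxan-3-yl]-4-methylhept-4-enoate | O=C(CC/C(C)=C/CC[C@H]1CC[C@H](CC(=O)OC)OC1)ON1C(=O)c2ccccc2C1=O
F3 | step 5 | (E)-4-methyl-7,7-bis(phenylsulfonyl)hept-4-enoic acid | OC(=O)CC/C(C)=C/CC(S(=O)(=O)c1ccccc1)S(=O)(=O)c1ccccc1
F4 | step 5 | (E)-7-[(3S,6S)-6-(2-methoxy-2-oxoethyl)-3,6-dihydro-2H-pyran-3-yl]-4-methyl-7,7-bis(phenylsulfonyl)hept-4-enoic acid | OC(=O)CC/C(C)=C/CC(S(=O)(=O)c1ccccc1)(S(=O)(=O)c1ccccc1)[C@H]1C=C[C@H](CC(=O)OC)OC1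
F5 | step 1 | 2-[(2S,5S)-5-acetoxy-5,6-dihydro-2H-pyran-2-yl]acetic acid | OC(=O)C[C@H]1C=C[C@H](OC(C)=O)CO1
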